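Numbering: ten-membered ring C1 (bears =CH2), C2, C3, C4 (butenolide β-carbon), C5 (lactone O–CH), C6=C7 (C7 bears CH3), C8 (OAc), C9, C10 (C=O); Cα is the butenolide α-carbon.
Enabling feature: C10 lies transannular (1,6) to C5, and C5 is allylic twice (to C6=C7 and to C4=Cα), with the lactone carbonyl cis to it on C4=Cα. Joining C5 to C10 on paper turns the target into decalinol 32 (ring A = C10, C1–C5; ring B = C5–C10), so the first cut is C5–O with C5–C10 re-formed.
Further cuts: C4–C5 (Heck), C4–Cα (crossed Claisen), C1–C10 (alkenyllithium addition), C5=C6 of ring B (metathesis), C7–C8 (crotylboration).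
Forward order: ring B enone 13 first, then the side chain onto C10, then ring A closed onto C5. Cutting the bond shared by rings A and B then opens the ten-membered ring and closes the butenolide in one flask.
Stereochemistry: C8 (S) comes from a catalyst-controlled anti crotylboration. C7, C10 and C5 of the decalin are relay centres set from C8 and erased later. Z-C4=Cα comes from a chelated enol triflate carried on with retention, Z-C6=C7 from ring B, and C5 (R) from lactone closure on the outer face of the opened ring.

Key step: step 17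

Remark on the chemistry: the carboxyl group of the key-step precursor is carried as its tert-butyl ester, because a free acid would form an acyl hypoiodite whose acyloxyl radical sits within reach of the weak C5–H bond; and C10 is made a carbinol before C5 is substituted, because ring B ketones that carry the C8 oxygen aromatise to p-cresol once they enolise.

Step 1
Reactants: 1 but-3-enoic acid
Product: 3 N-methoxy-N-methylbut-3-enamide, via 1-(but-3-enoyl)imidazole 2 (not isolated)
Conditions: CDI, CH2Cl2, 0 °C to rt; then MeNHOMe·HCl, rt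
Reagents that add atoms: 1,1'-carbonyldiimidazole, O=C(n1ccnc1)n1ccnc1 (imidazolyl group of 2 only); N,O-dimethylhydroxylamine hydrochloride, CNOC.Cl
Why: Weinreb amide formation through the acyl imidazolide is mild enough to keep the β,γ-alkene out of conjugation.

Step 2
Reactants: 3 N-methoxy-N-methylbut-3-enamide
Product: 5 N-methoxy-N-methyl-3-oxopropanamide, via secondary ozonide 4 (not isolated)
Conditions: O3, CH2Cl2, −78 °C; then Me2S, −78 °C to rt; used crude
Reagents that add atoms: ozone, [O-][O+]=O
Why: Ozonolysis with reductive work-up cleaves the only alkene and exposes C8 as the aldehyde, which is used at once because it is a 1,3-dicarbonyl compound.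

Step 3
Reactants: 5 N-methoxy-N-methyl-3-oxopropanamide; 6 (E)-crotylboronic acid pinacol ester
Product: 8 (3S,4R)-3-hydroxy-N-methoxy-N,4-dimethylhex-5-enamide, via O-boryl adduct 7 (not isolated)
Conditions: (R)-TRIP (5 mol %), toluene, −30 °C; aqueous work-up
Reagents that add atoms: none
Why: Chiral phosphoric acid-catalysed crotylboration through a closed chair transition state, in which the E-crotyl geometry gives the anti C7/C8 relationship and the (R)-catalyst directs attack to the Re face of the aldehyde, sets C8 as S and C7 as R.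

Step 4
Reactants: 8 (3S,4R)-3-hydroxy-N-methoxy-N,4-dimethylhex-5-enamide
Product: 9 (3S,4R)-3-(tert-butyldimethylsilyloxy)-N-methoxy-N,4-dimethylhex-5-enamide
Conditions: TBSOTf, 2,6-lutidine, CH2Cl2, −78 to 0 °C
Reagents that add atoms: tert-butyldimethylsilyl triflate, CC(C)(C)[Si](C)(C)OS(=O)(=O)C(F)(F)F
Why: Silyl ether formation with the reactive triflate protects the hindered C8 carbinol with a poor leaving group that later also shields one face of ring B.

Step 5
Reactants: 9 (3S,4R)-3-(tert-butyldimethylsilyloxy)-N-methoxy-N,4-dimethylhex-5-enamide; 10 vinylmagnesium bromide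
Product: 12 (5S,6R)-5-(tert-butyldimethylsilyloxy)-6-methylocta-1,7-dien-3-one, via magnesium chelate 11 (not isolated)
Conditions: THF, −78 to 0 °C; poured into cold 1 M HCl
Reagents that add atoms: none
Why: In this Weinreb ketone synthesis the chelate survives until the cold acid quench, so a single vinyl group (C5) is delivered and the freed amine is protonated before it can add to the enone.

Step 6
Reactants: 12 (5S,6R)-5-(tert-butyldimethylsilyloxy)-6-methylocta-1,7-dien-3-one
Product: 13 (4R,5S)-5-(tert-butyldimethylsilyloxy)-4-methylcyclohex-2-en-1-one (ring B enone; C7 R; C8 S; methyl cis to silyloxy)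
Conditions: second-generation Grubbs catalyst (3 mol %), CH2Cl2, 40 °C
Reagents that add atoms: none
Why: Ring-closing metathesis of two monosubstituted alkenes closes ring B at C5=C6 under neutral conditions, leaves C7 and C8 untouched, and turns the anti open-chain pair into the cis ring pair.

Step 7
Reactants: 14 diethyl malonate; 15 2,3-dibromopropene
Product: 17 diethyl 2-(2-bromoprop-2-en-1-yl)malonate, via sodium malonate enolate 16 (not isolated)
Conditions: NaH, THF, 0 °C; then 15, 0 °C to rt
Reagents that add atoms: none
Why: Malonic ester alkylation proceeds by SN2 at the allylic CH2Br (C2–C3 bond) while the vinylic C–Br bond stays inert.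

Step 8
Reactants: 17 diethyl 2-(2-bromoprop-2-en-1-yl)malonate
Product: 19 4-bromopent-4-enoic acid, via 2-(2-bromoallyl)malonic acid 18 (not isolated)
Conditions: LiOH, THF–H2O, rt; HCl; then neat, 140 °C
Reagents that add atoms: lithium hydroxide, [Li+].[OH-]
Why: Saponification and thermal decarboxylation of the malonic acid complete the malonic ester synthesis and leave the 2-bromoalkene intact.

Step 9
Reactants: 20 tert-butyl 3-hydroxypropanoate
Product: 21 tert-butyl 3-(tert-butyldimethylsilyloxy)propanoate
Conditions: TBSCl, imidazole, CH2Cl2, rt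
Reagents that add atoms: tert-butyldimethylsilyl chloride, CC(C)(C)[Si](C)(C)Cl
Why: Standard silylation of a primary alcohol gives the three-carbon unit (Cα, CH2O, carboxyl carbon) in protected form.

Step 10
Reactants: 19 4-bromopent-4-enoic acid; 13 ring B enone
Product: 23 4-[(1R,4R,5S)-5-(tert-butyldimethylsilyloxy)-1-hydroxy-4-methylcyclohex-2-en-1-yl]pent-4-enoic acid (C10 R), via lithium 4-lithiopent-4-enoate 22 (not isolated)
Conditions: 19, n-BuLi (1 equiv), then t-BuLi (2 equiv), THF, −78 °C; added to 13 and LaCl3·2LiCl, THF, −78 °C; AcOH quench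
Reagents that add atoms: none
Why: 1,2-Addition of an alkenyllithium (bromine–lithium exchange on the lithium carboxylate) to a cyclohexenone activated and kept from enolising by LaCl3·2LiCl forms C1–C10, and attack anti to the cis C7 methyl and C8 silyloxy groups sets C10 as R with the side chain cis to C7–H.

Step 11
Reactants: 23 hydroxy acid
Product: 25 4-[(1R,4R,5S)-5-(tert-butyldimethylsilyloxy)-4-methyl-1-(triethylsilyloxy)cyclohex-2-en-1-yl]pent-4-enoic acid, via triethylsilyl ester 24 (not isolated)
Conditions: TESOTf (2.5 equiv), 2,6-lutidine, CH2Cl2, −78 to 0 °C; then THF–H2O, rt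
Reagents that add atoms: triethylsilyl triflate, CC[Si](CC)(CC)OS(=O)(=O)C(F)(F)F
Why: Silylation of the tertiary alcohol with a silyl triflate (the silyl ester formed alongside hydrolyses in water) removes the C10 alkoxide, which would otherwise add to C4 and displace the triflate made in step 13.

Step 12
Reactants: 25 silyl-protected acid; 21 tert-butyl 3-(tert-butyldimethylsilyloxy)propanoate
Product: 28 tert-butyl 2-[(tert-butyldimethylsilyloxy)methyl]-3-oxo-6-[(1R,4R,5S)-5-(tert-butyldimethylsilyloxy)-4-methyl-1-(triethylsilyloxy)cyclohex-2-en-1-yl]hept-6-enoate (both Cα epimers), via acyl imidazolide 26 (not isolated), via lithium enolate 27 (not isolated)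
Conditions: 25, CDI, THF, rt; 21 (2.5 equiv), LDA, THF, −78 °C; combined at −78 °C; AcOH quench
Reagents that add atoms: 1,1'-carbonyldiimidazole, O=C(n1ccnc1)n1ccnc1 (imidazolyl group of 26 only)
Why: Crossed Claisen condensation of an ester enolate with an acyl imidazolide forms C4–Cα at −78 °C, where acylation outruns β-elimination of silanolate from the enolate, and the new Cα centre is of no consequence because it becomes sp2 in step 13.

Step 13
Reactants: 28 β-keto ester
Product: 29 tert-butyl (2Z)-2-[(tert-butyldimethylsilyloxy)methyl]-3-(trifluoromethylsulfonyloxy)-6-[(1R,4R,5S)-5-(tert-butyldimethylsilyloxy)-4-methyl-1-(triethylsilyloxy)cyclohex-2-en-1-yl]hepta-2,6-dienoate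
Conditions: Tf2O, LiOTf, Et3N, CH2Cl2, −78 to 0 °C
Reagents that add atoms: triflic anhydride, O=S(=O)(OS(=O)(=O)C(F)(F)F)C(F)(F)F
Why: O-Sulfonylation of the lithium-chelated enolate of a β-keto ester, in which enolate oxygen and ester carbonyl are held cis, gives the Z enol triflate and so places the carboxyl group on the future C5 side of C4=Cα.

Step 14
Reactants: 29 (Z)-enol triflate
Product: 30 tert-butyl (2Z)-3-(tert-butyldimethylsilyloxy)-2-[(4aR,6S,8aS)-6-(tert-butyldimethylsilyloxy)-7-methyl-4-methylidene-4a-(triethylsilyloxy)-3,4,4a,5,6,8a-hexahydronaphthalen-1(2H)-ylidene]propanoate (C5 S; C8 S; C10 R; cis-fused)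
Conditions: Pd(OAc)2 (10 mol %), dppp (20 mol %), K2CO3, toluene, 70 °C
Reagents that add atoms: none
Why: The intramolecular 6-exo Heck reaction of an alkenyl triflate on a cyclohexene, an established route to cis-decalins, inserts with retention of the alkenyl geometry on the face that carries the tether (C5 becomes S), and because C7–H is the only hydrogen syn to palladium, β-hydride elimination puts the alkene at C6=C7 and cannot touch C5–H.

Step 15
Reactants: 30 silyl-protected decalin
Product: 31 tert-butyl (2Z)-2-[(4aR,6S,8aS)-4a,6-dihydroxy-7-methyl-4-methylidene-3,4,4a,5,6,8a-hexahydronaphthalen-1(2H)-ylidene]-3-hydroxypropanoate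
Conditions: TBAF, AcOH (1:1), THF, 0 to 40 °C
Reagents that add atoms: none
Why: Fluoride desilylation buffered with acetic acid removes all three silyl groups without deprotonating the doubly allylic C5–H or generating a free C10 alkoxide.

Step 16
Reactants: 31 triol
Product: 32 tert-butyl (2Z)-3-acetoxy-2-[(4aR,6S,8aS)-6-acetoxy-4a-hydroxy-7-methyl-4-methylidene-3,4,4a,5,6,8a-hexahydronaphthalen-1(2H)-ylidene]propanoate (decalinol; key-step precursor)
Conditions: Ac2O, pyridine, DMAP (cat.), CH2Cl2, 0 °C
Reagents that add atoms: acetic anhydride, CC(=O)OC(C)=O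
Why: Acetylation takes the primary and the secondary allylic alcohol, while the hindered tertiary C10 alcohol does not react at 0 °C.

Step 17
Reactants: 32 decalinol tert-butyl ester
Product: 35 CNP0272505.1 (target; C5 R; C8 S), via C10 hypoiodite 33 (not isolated), via C5 allylic iodide 34 (not isolated)
Conditions: PhI(OAc)2 (1.5 equiv), I2 (0.5 equiv), cyclohexane–CH2Cl2, white LED, 10 °C
Reagents that add atoms: iodine, [I][I] (iodine atom of 33 and 34 only)
Why: Proposed new method: acetyl hypoiodite formed from PhI(OAc)2 and I2 turns the C10 alcohol into hypoiodite 33, visible light breaks its O–I bond, and the tertiary alkoxyl radical cuts C5–C10 rather than C1–C10 (alkenyl radical) or C9–C10 (primary radical), since this is the only cleavage that leaves a pentadienyl-type radical (spin on C5, C7 and Cα) and an enone at C10 at the same time. Iodine transfer gives the doubly allylic iodide 34, which ionises (or the radical is oxidised directly by trivalent iodine), and the carbonyl oxygen of the cis tert-butyl ester closes on C5 while the resulting oxonium ion sheds isobutene. The closest known reaction type is the hypoiodite β-fragmentation of bicyclic tertiary alcohols to medium-ring ketones, and the new element is ending it with a radical-polar crossover lactonisation at a dienyl position. The ten-membered ring arises by ring expansion (scission of the bond common to rings A and B) and the butenolide by 5-exo closure of oxygen on C5, whereas the C7 terminus would require a seven-membered ring. C5 is expected as R because the ester lies on the periphery of the new ring and can reach only the outer lobe at C5, the one opposite the departing C10 carbonyl, which for the (5S,10R) decalinol 32 corresponds to 5R; backside displacement of iodide from inside the ring is out of reach, and exposing the other lobe would require dragging C5–H through the ring. The step needs O–I homolysis to outrun electrophilic iodination of the C6=C7 and C1 alkenes and hydrogen abstraction at C5–H, which is secured by masking the acid as an ester (no acyl hypoiodite next to C5–H), by substoichiometric iodine and by a non-polar medium.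

Compound list
1 | but-3-enoic acid | C=CCC(=O)O | starting material
2 | 1-(but-3-enoyl)imidazole | C=CCC(=O)n1ccnc1 | intermediate
3 | N-methoxy-N-methylbut-3-enamide | C=CCC(=O)N(C)OC | intermediate
4 | secondary ozonide of 3: N-methoxy-N-methyl-2-(1,2,4-trioxolan-3-yl)acetamide | CON(C)C(=O)CC1OCOO1 | intermediate
5 | N-methoxy-N-methyl-3-oxopropanamide | CON(C)C(=O)CC=O | intermediate
6 | (E)-crotylboronic acid pinacol ester | C/C=C/CB1OC(C)(C)C(C)(C)O1 | starting material
7 | O-pinacolboryl derivative of 8 | CON(C)C(=O)C[C@H](OB1OC(C)(C)C(C)(C)O1)[C@H](C)C=C | intermediate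
8 | (3S,4R)-3-hydroxy-N-methoxy-N,4-dimethylhex-5-enamide | CON(C)C(=O)C[C@H](O)[C@H](C)C=C | intermediate
9 | (3S,4R)-3-(tert-butyldimethylsilyloxy)-N-methoxy-N,4-dimethylhex-5-enamide | CON(C)C(=O)C[C@H](O[Si](C)(C)C(C)(C)C)[C@H](C)C=C | intermediate
10 | vinylmagnesium bromide | C=C[Mg]Br | starting material
11 | bromomagnesium hemiaminal chelate from 9 and 10 | C=CC(O[Mg]Br)(N(C)OC)C[C@H](O[Si](C)(C)C(C)(C)C)[C@H](C)C=C | intermediate
12 | (5S,6R)-5-(tert-butyldimethylsilyloxy)-6-methylocta-1,7-dien-3-one | C=CC(=O)C[C@H](O[Si](C)(C)C(C)(C)C)[C@H](C)C=C | intermediate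
13 | (4R,5S)-5-(tert-butyldimethylsilyloxy)-4-methylcyclohex-2-en-1-one (ring B enone) | O=C1C[C@H](O[Si](C)(C)C(C)(C)C)[C@H](C)C=C1 | intermediate
14 | diethyl malonate | CCOC(=O)CC(=O)OCC | starting material
15 | 2,3-dibromopropene | C=C(Br)CBr | starting material
16 | sodium enolate of diethyl malonate | [Na+].CCOC(=O)[CH-]C(=O)OCC | intermediate
17 | diethyl 2-(2-bromoprop-2-en-1-yl)malonate | C=C(Br)CC(C(=O)OCC)C(=O)OCC | intermediate
18 | 2-(2-bromoprop-2-en-1-yl)malonic acid | C=C(Br)CC(C(=O)O)C(=O)O | intermediate
19 | 4-bromopent-4-enoic acid | C=C(Br)CCC(=O)O | intermediate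
20 | tert-butyl 3-hydroxypropanoate | CC(C)(C)OC(=O)CCO | starting material
21 | tert-butyl 3-(tert-butyldimethylsilyloxy)propanoate | CC(C)(C)OC(=O)CCO[Si](C)(C)C(C)(C)C | intermediate
22 | lithium 4-lithiopent-4-enoate | [Li+].[O-]C(=O)CCC([Li])=C | intermediate
23 | 4-[(1R,4R,5S)-5-(tert-butyldimethylsilyloxy)-1-hydroxy-4-methylcyclohex-2-en-1-yl]pent-4-enoic acid | C=C(CCC(=O)O)[C@]1(O)C=C[C@@H](C)[C@@H](O[Si](C)(C)C(C)(C)C)C1 | intermediate
24 | triethylsilyl ester of 25 | C=C(CCC(=O)O[Si](CC)(CC)CC)[C@]1(O[Si](CC)(CC)CC)C=C[C@@H](C)[C@@H](O[Si](C)(C)C(C)(C)C)C1 | intermediate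
25 | 4-[(1R,4R,5S)-5-(tert-butyldimethylsilyloxy)-4-methyl-1-(triethylsilyloxy)cyclohex-2-en-1-yl]pent-4-enoic acid | C=C(CCC(=O)O)[C@]1(O[Si](CC)(CC)CC)C=C[C@@H](C)[C@@H](O[Si](C)(C)C(C)(C)C)C1 | intermediate
26 | acyl imidazolide of 25 | C=C(CCC(=O)n2ccnc2)[C@]1(O[Si](CC)(CC)CC)C=C[C@@H](C)[C@@H](O[Si](C)(C)C(C)(C)C)C1 | intermediate
27 | lithium enolate of 21 | [Li+].[O-]C(OC(C)(C)C)=CCO[Si](C)(C)C(C)(C)C | intermediate
28 | β-keto ester (name in step 12; Cα epimers) | C=C(CCC(=O)C(CO[Si](C)(C)C(C)(C)C)C(=O)OC(C)(C)C)[C@]1(O[Si](CC)(CC)CC)C=C[C@@H](C)[C@@H](O[Si](C)(C)C(C)(C)C)C1 | intermediate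
29 | (Z)-enol triflate (name in step 13; triflate cis to ester) | C=C(CC/C(OS(=O)(=O)C(F)(F)F)=C(\CO[Si](C)(C)C(C)(C)C)C(=O)OC(C)(C)C)[C@]1(O[Si](CC)(CC)CC)C=C[C@@H](C)[C@@H](O[Si](C)(C)C(C)(C)C)C1 | intermediate
30 | silyl-protected cis-decalin (name in step 14; 5S,8S,10R; Z-C4=Cα) | C=C1CC/C(=C(\CO[Si](C)(C)C(C)(C)C)C(=O)OC(C)(C)C)[C@@H]2C=C(C)[C@@H](O[Si](C)(C)C(C)(C)C)C[C@]12O[Si](CC)(CC)CC | intermediate
31 | decalin triol (name in step 15; 5S,8S,10R) | C=C1CC/C(=C(\CO)C(=O)OC(C)(C)C)[C@@H]2C=C(C)[C@@H](O)C[C@]12O | intermediate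
32 | decalinol diacetate tert-butyl ester (name in step 16; 5S,8S,10R; key-step precursor) | C=C1CC/C(=C(\COC(C)=O)C(=O)OC(C)(C)C)[C@@H]2C=C(C)[C@@H](OC(C)=O)C[C@]12O | intermediate
33 | C10 hypoiodite of 32 | C=C1CC/C(=C(\COC(C)=O)C(=O)OC(C)(C)C)[C@@H]2C=C(C)[C@@H](OC(C)=O)C[C@]12OI | intermediate
34 | tert-butyl (2Z)-3-acetoxy-2-[(3Z,5S)-5-acetoxy-2-iodo-4-methyl-8-methylidene-7-oxocyclodec-3-en-1-ylidene]propanoate (C5 not defined) | C=C1CC/C(=C(\COC(C)=O)C(=O)OC(C)(C)C)C(I)/C=C(/C)[C@@H](OC(C)=O)CC1=O | intermediate
35 | CNP0272505.1: ten-membered carbocycle fused at C4–C5 to a butenolide; C1 exo-methylene; C10 ketone; Z-C6=C7(CH3); (8S)-acetate; Cα acetoxymethyl; (5R) | C=C1CCC2=C(COC(C)=O)C(=O)O[C@@H]2/C=C(/C)[C@@H](OC(C)=O)CC1=O | target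

Total steps: 17. Longest linear sequence: 14 steps (steps 1–6 and 10–17).

Steps most likely to fail

1. Step 17.
What may go wrong:
- electrophilic attack of acetyl hypoiodite on the C6=C7 or C1 alkene before the O–I bond is homolysed;
- capture of the dienyl intermediate by acetate or at C7;
- proton loss instead of lactone closure;
- low facial selectivity at C5.

Fallback: scission and C–O closure are separated and iodine is left out. Setting out from 32, Pb(OAc)4 with CaCO3 in benzene at 80 °C effects the known β-fragmentation of a tertiary alcohol through its lead alkoxide, with acetate transfer to the stabilised carbon. This should give the ring-opened C5 acetoxy keto ester F1. Catalytic Sc(OTf)3 in CH2Cl2 at −20 °C then ionises only the doubly allylic acetate. The tert-butyl ester closes on C5 with loss of isobutene, a known acid-induced lactonisation of tert-butyl esters onto allyl cations. This returns to the route at 35.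

2. Step 14.
What may go wrong:
- slow migratory insertion of the tetrasubstituted alkenylpalladium into the hindered C5=C6 alkene next to the quaternary C10, so that hydrolysis or reduction of the triflate takes over;
- double-bond migration by re-addition of palladium hydride.

Fallback: the alkenyl–palladium bond is made by transmetalation instead of oxidative addition. Setting out from 29, Miyaura borylation (B2pin2, PdCl2(PPh3)2, PPh3, KOPh, toluene, 50 °C) with retention gives the (E)-alkenylboronate F2. A base-free oxidative boron Heck cyclisation on divalent palladium follows (Pd(OAc)2, 2,9-dimethyl-1,10-phenanthroline, O2, DMF, 25 to 50 °C). It closes C4–C5 with the same syn insertion and syn elimination and returns to the route at 30.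

3. Step 10.
What may go wrong:
- enolisation of the β-silyloxy enone by the strongly basic, poorly soluble dianion, followed by loss of silanolate and aromatisation;
- incomplete facial selectivity at C10, which would leave material that cannot undergo the β-hydride elimination of step 14.

Fallback: the side chain is brought in one oxidation level lower as a soluble monoanion. Setting out from 19:
- BH3·THF gives 4-bromopent-4-en-1-ol F3.
- TESCl and imidazole give its triethylsilyl ether F4.
- Bromine–lithium exchange (t-BuLi, Et2O, −78 °C) and addition to 13 with LaCl3·2LiCl give the tertiary alcohol F5.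
- TESOTf and 2,6-lutidine give the bis(triethylsilyl) ether F6.
- PPTS in MeOH–CH2Cl2 at −10 °C frees only the primary alcohol F7.
- TEMPO with PhI(OAc)2 in MeCN–H2O oxidises F7 to the acid, which returns to the route at 25.

Further compounds
F1 | step 17 | tert-butyl (2Z)-3-acetoxy-2-[(3Z,5S)-2,5-diacetoxy-4-methyl-8-methylidene-7-oxocyclodec-3-en-1-ylidene]propanoate | C=C1CC/C(=C(\COC(C)=O)C(=O)OC(C)(C)C)C(OC(C)=O)/C=C(/C)[C@@H](OC(C)=O)CC1=O
F2 | step 14 | (E)-alkenylboronic acid pinacol ester corresponding to 29 (boron cis to ester) | C=C(CC/C(B2OC(C)(C)C(C)(C)O2)=C(\CO[Si](C)(C)C(C)(C)C)C(=O)OC(C)(C)C)[C@]1(O[Si](CC)(CC)CC)C=C[C@@H](C)[C@@H](O[Si](C)(C)C(C)(C)C)C1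
F3 | step 10 | 4-bromopent-4-en-1-ol | C=C(Br)CCCO
F4 | step 10 | (4-bromopent-4-en-1-yloxy)triethylsilane | C=C(Br)CCCO[Si](CC)(CC)CC
F5 | step 10 | (1R,4R,5S)-5-(tert-butyldimethylsilyloxy)-4-methyl-1-[5-(triethylsilyloxy)pent-1-en-2-yl]cyclohex-2-en-1-ol | C=C(CCCO[Si](CC)(CC)CC)[C@]1(O)C=C[C@@H](C)[C@@H](O[Si](C)(C)C(C)(C)C)C1
F6 | step 10 | triethylsilyl ether of F5 | C=C(CCCO[Si](CC)(CC)CC)[C@]1(O[Si](CC)(CC)CC)C=C[C@@H](C)[C@@H](O[Si](C)(C)C(C)(C)C)C1
F7 | step 10 | 4-[(1R,4R,5S)-5-(tert-butyldimethylsilyloxy)-4-methyl-1-(triethylsilyloxy)cyclohex-2-en-1-yl]pent-4-en-1-ol | C=C(CCCO)[C@]1(O[Si](CC)(CC)CC)C=C[C@@H](C)[C@@H](O[Si](C)(C)C(C)(C)C)C1
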